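**Retrosynthetic overview**

- The strategy rests on the two acyl arms. Numbered from the ester carbonyl (C1), the stereocentre C3 is β to the ester and carries the alkenyl carbon C4 of the (E)-C4=C5 ethylidene unit. Both C3–C4 bonds are cut to give a bis[(E)-enoate] of the cyclopentane core and two equivalents of an alkenylboron reagent. They are joined by a two-directional rhodium–BINAP 1,4-addition that closes no ring.
- The four aldehydes travel as diethyl acetals and the core 1,3-diol as an acetonide, so one aqueous acid step ends the synthesis.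
- The bis-enoate comes from the bis-acrylate of the core diol by double cross-metathesis with 4,4-diethoxybut-1-ene. The boronate comes from crotonaldehyde through the (Z)-2-bromo enal, its acetal and lithium–bromine exchange.
- The only ring, the cyclopentane, is made first: the cyclohexene of (S)-carvone is contracted by ozonolysis and intramolecular aldol condensation, after which directed hydrogenation and C-epimerisation give the all-trans ring.

Key step: step 18

Remark on the chemistry: the aldehyde carbons are carried as diethyl acetals and not as silyl-protected alcohols, because every free alcohol would sit δ to an ester carbonyl and could lactonise with loss of the core. The boron partner is therefore a pinacol ester. (R)-BINAP is assigned from the usual facial model for (E)-enoates and should be confirmed on a model ester.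

**Route**

Step 1
Reactants: 1 (S)-(+)-carvone
Product: 2 (5S)-5-(3-chloroprop-1-en-2-yl)-2-methylcyclohex-2-en-1-one
Conditions: Ca(OCl)2, CO2 (dry ice), CH2Cl2/H2O, 0 °C
Reagents that add atoms: calcium hypochlorite, [Ca+2].[O-]Cl.[O-]Cl
Why: HOCl formed in the flask chlorinates the electron-rich 1,1-disubstituted alkene by an ene-type pathway with allylic transposition, which regenerates a 2-propenyl unit now carrying CH2Cl, while the electron-poor enone alkene and C5 are untouched.

Step 2
Reactants: 2 (5S)-5-(3-chloroprop-1-en-2-yl)-2-methylcyclohex-2-en-1-one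
Product: 3 2-[(1S)-4-methyl-5-oxocyclohex-3-en-1-yl]prop-2-en-1-yl acetate
Conditions: KOAc, Bu4NI (cat.), DMF, 40 °C
Reagents that add atoms: potassium acetate, CC(=O)[O-].[K+]
Why: Nucleophilic substitution of the primary allylic chloride by acetate, in which the direct and the allylic pathway lead to the same product.

Step 3
Reactants: 3 2-[(1S)-4-methyl-5-oxocyclohex-3-en-1-yl]prop-2-en-1-yl acetate
Product: 5 (1S,5S)-5-(3-hydroxyprop-1-en-2-yl)-2-methylcyclohex-2-en-1-ol, via cis-hydroxy acetate 4 (not isolated)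
Conditions: NaBH4, CeCl3·7H2O, MeOH, −78 °C; then K2CO3, MeOH, rt
Reagents that add atoms: none
Why: Luche reduction adds hydride 1,2 and axially to the enone, which should give the cis (1S) allylic alcohol, and carbonate-promoted methanolysis then removes the acetate in the same flask.

Step 4
Reactants: 5 (1S,5S)-5-(3-hydroxyprop-1-en-2-yl)-2-methylcyclohex-2-en-1-ol
Product: 6 2-[(1S,5S)-5-hydroxy-4-methylcyclohex-3-en-1-yl]propane-1,3-diol
Conditions: 9-BBN (excess), THF, 0 °C → rt; then NaOH, H2O2, 0 °C
Reagents that add atoms: hydrogen peroxide, OO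
Why: Hydroboration–oxidation with 9-BBN takes the unhindered 1,1-disubstituted alkene anti-Markovnikov in preference to the trisubstituted ring alkene, and no stereocentre arises because the two arms of the new 1,3-diol are identical.

Step 5
Reactants: 6 2-[(1S,5S)-5-hydroxy-4-methylcyclohex-3-en-1-yl]propane-1,3-diol
Product: 7 (1S,5S)-5-(2,2-dimethyl-1,3-dioxan-5-yl)-2-methylcyclohex-2-en-1-ol
Conditions: Me2C(OMe)2, PPTS (cat.), acetone, rt
Reagents that add atoms: 2,2-dimethoxypropane, COC(C)(C)OC
Why: Acid-catalysed transketalisation closes the six-membered acetonide on the primary 1,3-diol and leaves the isolated secondary allylic alcohol free.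

Step 6
Reactants: 7 (1S,5S)-5-(2,2-dimethyl-1,3-dioxan-5-yl)-2-methylcyclohex-2-en-1-ol
Product: 8 (1R,5S)-5-(2,2-dimethyl-1,3-dioxan-5-yl)-2-methylcyclohex-2-en-1-yl benzoate
Conditions: PhCO2H, PPh3, DIAD, THF, 0 °C → rt
Reagents that add atoms: benzoic acid, OC(=O)c1ccccc1
Why: The Mitsunobu reaction inverts the allylic carbinol centre, which gives the trans relationship between the ring oxygen and the C5 side chain that the target needs and that the hydride reduction cannot give directly; the benzoate then serves as protecting group.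

Step 7
Reactants: 8 (1R,5S)-5-(2,2-dimethyl-1,3-dioxan-5-yl)-2-methylcyclohex-2-en-1-yl benzoate
Product: 9 (3R,5R)-5-(2,2-dimethyl-1,3-dioxan-5-yl)-2,7-dioxoheptan-3-yl benzoate
Conditions: O3, CH2Cl2, −78 °C; then Me2S, −78 °C → rt
Reagents that add atoms: ozone, [O-][O+]=O
Why: Ozonolysis with reductive work-up cleaves the only alkene, the trisubstituted ring C=C, to the methyl ketone and the aldehyde without touching either stereocentre.

Step 8
Reactants: 9 (3R,5R)-5-(2,2-dimethyl-1,3-dioxan-5-yl)-2,7-dioxoheptan-3-yl benzoate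
Product: 10 (1R,4S)-4-(2,2-dimethyl-1,3-dioxan-5-yl)-3-formyl-2-methylcyclopent-2-en-1-yl benzoate
Conditions: Bn2NH2+ CF3CO2− (cat.), toluene, 50 °C
Reagents that add atoms: none
Why: In this intramolecular aldol condensation the aldehyde reacts as its enamine with the methyl ketone to close the five-membered ring, dehydration gives the conjugated cyclopentene carbaldehyde, and the weakly acidic ammonium salt should not enolise the benzoyloxy-bearing carbon.

Step 9
Reactants: 10 (1R,4S)-4-(2,2-dimethyl-1,3-dioxan-5-yl)-3-formyl-2-methylcyclopent-2-en-1-yl benzoate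
Product: 11 (1R,4S)-4-(2,2-dimethyl-1,3-dioxan-5-yl)-3-(hydroxymethyl)-2-methylcyclopent-2-en-1-ol
Conditions: iBu2AlH (excess), CH2Cl2, −78 → 0 °C; aq. KNaC4H4O6
Reagents that add atoms: none
Why: iBu2AlH reduces the enal 1,2 to the allylic alcohol and cleaves the benzoate reductively in the same operation.

Step 10
Reactants: 11 (1R,4S)-4-(2,2-dimethyl-1,3-dioxan-5-yl)-3-(hydroxymethyl)-2-methylcyclopent-2-en-1-ol
Product: 12 (1R,2R,3R,4R)-4-(2,2-dimethyl-1,3-dioxan-5-yl)-3-(hydroxymethyl)-2-methylcyclopentan-1-ol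
Conditions: H2 (1 atm), [Ir(cod)(PCy3)(py)]PF6 (cat.), CH2Cl2, rt
Reagents that add atoms: none
Why: In this hydroxyl-directed hydrogenation the cationic iridium catalyst binds the ring hydroxyl and adds both hydrogens syn to it, on the face that is also free of the dioxanyl group, which sets the methyl-bearing centre trans to the hydroxyl (R) and leaves the hydroxymethyl centre provisionally cis to the methyl group.

Step 11
Reactants: 12 (1R,2R,3R,4R)-4-(2,2-dimethyl-1,3-dioxan-5-yl)-3-(hydroxymethyl)-2-methylcyclopentan-1-ol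
Product: 13 (1R,2R,3R,5S)-5-(2,2-dimethyl-1,3-dioxan-5-yl)-3-hydroxy-2-methylcyclopentane-1-carbaldehyde
Conditions: TEMPO (cat.), PhI(OAc)2, CH2Cl2, rt
Reagents that add atoms: none
Why: The oxoammonium oxidation takes the primary alcohol selectively over the secondary one and so makes the wrongly configured ring carbon epimerisable; the trans-disposed ring hydroxyl cannot close a lactol, so the oxidation should stop at the aldehyde.

Step 12
Reactants: 13 (1R,2R,3R,5S)-5-(2,2-dimethyl-1,3-dioxan-5-yl)-3-hydroxy-2-methylcyclopentane-1-carbaldehyde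
Product: 15 (1R,2R,3S,4R)-4-(2,2-dimethyl-1,3-dioxan-5-yl)-3-(hydroxymethyl)-2-methylcyclopentan-1-ol, via all-trans aldehyde 14 (not isolated)
Conditions: DBU, MeOH, rt; then NaBH4, 0 °C
Reagents that add atoms: none
Why: Base epimerisation moves the formyl group from the face it shares with both neighbours to the all-trans arrangement under thermodynamic control, and borohydride reduction then fixes this centre (S) as the hydroxymethyl carbon.

Step 13
Reactants: 16 (E)-crotonaldehyde
Product: 18 (2Z)-2-bromobut-2-enal, via 2,3-dibromobutanal 17 (not isolated)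
Conditions: Br2, CH2Cl2, 0 °C; then Et3N, 0 °C → rt
Reagents that add atoms: bromine, BrBr
Why: Bromine addition followed by amine-induced dehydrobromination should give the α-bromo enal as the (Z)-isomer, in which the methyl group is trans to the formyl group.

Step 14
Reactants: 18 (2Z)-2-bromobut-2-enal
Product: 19 (2Z)-2-bromo-1,1-diethoxybut-2-ene
Conditions: HC(OEt)3, EtOH, TsOH·H2O (cat.), rt
Reagents that add atoms: triethyl orthoformate, CCOC(OCC)OCC; ethanol, CCO
Why: Orthoformate acetalisation masks the aldehyde under mild acid without changing the alkene geometry.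

Step 15
Reactants: 19 (2Z)-2-bromo-1,1-diethoxybut-2-ene
Product: 21 2-[(2E)-1,1-diethoxybut-2-en-2-yl]-4,4,5,5-tetramethyl-1,3,2-dioxaborolane, via alkenyllithium 20 (not isolated)
Conditions: t-BuLi (2 equiv), Et2O, −78 °C; then iPrOBpin, −78 °C → rt; aq. NH4Cl
Reagents that add atoms: 2-isopropoxy-4,4,5,5-tetramethyl-1,3,2-dioxaborolane, CC(C)OB1OC(C)(C)C(C)(C)O1
Why: Lithium–bromine exchange proceeds with retention of alkene geometry at −78 °C and the alkenyllithium is trapped by the borate ester, which gives the boronate with the methyl group cis to boron.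

Step 16
Reactants: 15 (1R,2R,3S,4R)-4-(2,2-dimethyl-1,3-dioxan-5-yl)-3-(hydroxymethyl)-2-methylcyclopentan-1-ol; 22 acryloyl chloride (two equivalents incorporated, used in excess)
Product: 23 [(1S,2R,3R,5R)-3-(acryloyloxy)-5-(2,2-dimethyl-1,3-dioxan-5-yl)-2-methylcyclopentyl]methyl acrylate
Conditions: acryloyl chloride (2.6 equiv), iPr2NEt, DMAP (cat.), CH2Cl2, −20 → 0 °C
Reagents that add atoms: none
Why: DMAP-catalysed acylation with two equivalents of the acid chloride esterifies first the primary and then the secondary hydroxyl, so that one acryloyl unit is installed on each oxygen of the diol.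

Step 17
Reactants: 23 [(1S,2R,3R,5R)-3-(acryloyloxy)-5-(2,2-dimethyl-1,3-dioxan-5-yl)-2-methylcyclopentyl]methyl acrylate; 24 4,4-diethoxybut-1-ene (two equivalents incorporated, used in excess)
Product: 25 [(1S,2R,3R,5R)-3-{[(2E)-5,5-diethoxypent-2-enoyl]oxy}-5-(2,2-dimethyl-1,3-dioxan-5-yl)-2-methylcyclopentyl]methyl (2E)-5,5-diethoxypent-2-enoate
Conditions: 4,4-diethoxybut-1-ene (6 equiv), second-generation Hoveyda–Grubbs catalyst RuCl2(H2IMes)(=CH-C6H4-2-OiPr) (cat.), CH2Cl2, 40 °C
Reagents that add atoms: none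
Why: Olefin cross-metathesis of each of the two acrylate arms (type 2 olefin) with one molecule of the terminal homoallylic acetal (type 1 olefin) favours the cross product, releases one ethene per arm and should give the (E)-enoates.

Step 18
Reactants: 25 [(1S,2R,3R,5R)-3-{[(2E)-5,5-diethoxypent-2-enoyl]oxy}-5-(2,2-dimethyl-1,3-dioxan-5-yl)-2-methylcyclopentyl]methyl (2E)-5,5-diethoxypent-2-enoate; 21 2-[(2E)-1,1-diethoxybut-2-en-2-yl]-4,4,5,5-tetramethyl-1,3,2-dioxaborolane (two equivalents incorporated, used in excess)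
Product: 26 [(1S,2R,3R,5R)-3-{[(3S,4E)-3-(2,2-diethoxyethyl)-4-(diethoxymethyl)hex-4-enoyl]oxy}-5-(2,2-dimethyl-1,3-dioxan-5-yl)-2-methylcyclopentyl]methyl (3S,4E)-3-(2,2-diethoxyethyl)-4-(diethoxymethyl)hex-4-enoate
Conditions: [RhCl(C2H4)2]2 (5 mol%), (R)-BINAP (11 mol%), aq. K3PO4, 1,4-dioxane/H2O (10:1), 50 °C
Reagents that add atoms: none
Why: The chloride-bridged precursor and (R)-BINAP give, with aqueous phosphate, a monovalent rhodium hydroxide that transmetalates with boronate 21 with retention of alkene geometry, the alkenylrhodium inserts the enoate C=C to give an oxa-π-allyl rhodium enolate, and water protonates this to release the ester and regenerate the hydroxide. The closest known reaction type is the rhodium–BINAP asymmetric 1,4-addition of aryl- and alkenylboron reagents to (E)-α,β-unsaturated esters (Hayashi–Miyaura reaction), applied here twice on one substrate with an α-branched alkenyl group. No ring is closed. Each new C3 centre is set by the ligand: (R)-BINAP is expected to deliver the alkenyl group to the Cα-Re/Cβ-Si face of the (E)-enoate, the mirror image of the sense in which (S)-BINAP gives (R)-3-arylbutanoates from crotonates, which corresponds to S at both C3, and the ring stereocentres lie four and five bonds away so that both arms should follow the catalyst. The step needs 1,4-addition at both arms without ester cleavage, full transfer of the C4=C5 geometry and high facial selectivity; these are secured by the (E)-geometry of both enoates from the metathesis, by the methyl group fixed cis to boron in 21, by the mild phosphate base, and by the cod-free rhodium source, which leaves no achiral diene-bound rhodium to cause a racemic background reaction.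

Step 19
Reactants: 26 [(1S,2R,3R,5R)-3-{[(3S,4E)-3-(2,2-diethoxyethyl)-4-(diethoxymethyl)hex-4-enoyl]oxy}-5-(2,2-dimethyl-1,3-dioxan-5-yl)-2-methylcyclopentyl]methyl (3S,4E)-3-(2,2-diethoxyethyl)-4-(diethoxymethyl)hex-4-enoate
Product: 27 [(1S,2R,3R,5R)-5-(1,3-dihydroxypropan-2-yl)-3-{[(3S,4E)-4-formyl-3-(2-oxoethyl)hex-4-enoyl]oxy}-2-methylcyclopentyl]methyl (3S,4E)-4-formyl-3-(2-oxoethyl)hex-4-enoate (target)
Conditions: 1 M aq. HCl, THF, 0 °C → rt
Reagents that add atoms: water, O
Why: Aqueous acid hydrolyses the four diethyl acetals (the two allylic ones fastest) and the acetonide in one operation, while the esters, the trisubstituted (E)-alkenes and the C3 centres, which are not α to any carbonyl, should be unaffected.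

**Compound list**

1 | (S)-(+)-carvone, (5S)-2-methyl-5-(prop-1-en-2-yl)cyclohex-2-en-1-one | O=C1C[C@H](CC=C1C)C(C)=C | starting material
2 | (5S)-5-(3-chloroprop-1-en-2-yl)-2-methylcyclohex-2-en-1-one | O=C1C[C@H](CC=C1C)C(CCl)=C | intermediate
3 | 2-[(1S)-4-methyl-5-oxocyclohex-3-en-1-yl]prop-2-en-1-yl acetate | O=C1C[C@H](CC=C1C)C(COC(C)=O)=C | intermediate
4 | 2-[(1S,5S)-5-hydroxy-4-methylcyclohex-3-en-1-yl]prop-2-en-1-yl acetate | O[C@H]1C[C@H](CC=C1C)C(COC(C)=O)=C | intermediate (not isolated)
5 | (1S,5S)-5-(3-hydroxyprop-1-en-2-yl)-2-methylcyclohex-2-en-1-ol | O[C@H]1C[C@H](CC=C1C)C(CO)=C | intermediate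
6 | 2-[(1S,5S)-5-hydroxy-4-methylcyclohex-3-en-1-yl]propane-1,3-diol | O[C@H]1C[C@H](CC=C1C)C(CO)CO | intermediate
7 | (1S,5S)-5-(2,2-dimethyl-1,3-dioxan-5-yl)-2-methylcyclohex-2-en-1-ol | O[C@H]1C[C@H](CC=C1C)C2COC(C)(C)OC2 | intermediate
8 | (1R,5S)-5-(2,2-dimethyl-1,3-dioxan-5-yl)-2-methylcyclohex-2-en-1-yl benzoate | O=C(O[C@@H]1C[C@H](CC=C1C)C2COC(C)(C)OC2)c3ccccc3 | intermediate
9 | (3R,5R)-5-(2,2-dimethyl-1,3-dioxan-5-yl)-2,7-dioxoheptan-3-yl benzoate | CC(=O)[C@H](OC(=O)c1ccccc1)C[C@H](CC=O)C2COC(C)(C)OC2 | intermediate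
10 | (1R,4S)-4-(2,2-dimethyl-1,3-dioxan-5-yl)-3-formyl-2-methylcyclopent-2-en-1-yl benzoate | O=CC1=C(C)[C@H](OC(=O)c2ccccc2)C[C@H]1C3COC(C)(C)OC3 | intermediate
11 | (1R,4S)-4-(2,2-dimethyl-1,3-dioxan-5-yl)-3-(hydroxymethyl)-2-methylcyclopent-2-en-1-ol | OCC1=C(C)[C@H](O)C[C@H]1C2COC(C)(C)OC2 | intermediate
12 | (1R,2R,3R,4R)-4-(2,2-dimethyl-1,3-dioxan-5-yl)-3-(hydroxymethyl)-2-methylcyclopentan-1-ol | OC[C@H]1[C@@H](C)[C@H](O)C[C@H]1C2COC(C)(C)OC2 | intermediate
13 | (1R,2R,3R,5S)-5-(2,2-dimethyl-1,3-dioxan-5-yl)-3-hydroxy-2-methylcyclopentane-1-carbaldehyde | O=C[C@H]1[C@@H](C)[C@H](O)C[C@H]1C2COC(C)(C)OC2 | intermediate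
14 | (1S,2R,3R,5S)-5-(2,2-dimethyl-1,3-dioxan-5-yl)-3-hydroxy-2-methylcyclopentane-1-carbaldehyde | O=C[C@@H]1[C@@H](C)[C@H](O)C[C@H]1C2COC(C)(C)OC2 | intermediate (not isolated)
15 | (1R,2R,3S,4R)-4-(2,2-dimethyl-1,3-dioxan-5-yl)-3-(hydroxymethyl)-2-methylcyclopentan-1-ol (core diol acetonide) | OC[C@@H]1[C@@H](C)[C@H](O)C[C@H]1C2COC(C)(C)OC2 | intermediate
16 | (E)-crotonaldehyde | C/C=C/C=O | starting material
17 | 2,3-dibromobutanal | CC(Br)C(Br)C=O | intermediate (not isolated)
18 | (2Z)-2-bromobut-2-enal | C/C=C(\Br)C=O | intermediate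
19 | (2Z)-2-bromo-1,1-diethoxybut-2-ene | C/C=C(\Br)C(OCC)OCC | intermediate
20 | [(2E)-1,1-diethoxybut-2-en-2-yl]lithium | C/C=C(\[Li])C(OCC)OCC | intermediate (not isolated)
21 | 2-[(2E)-1,1-diethoxybut-2-en-2-yl]-4,4,5,5-tetramethyl-1,3,2-dioxaborolane | C/C=C(\B1OC(C)(C)C(C)(C)O1)C(OCC)OCC | intermediate
22 | acryloyl chloride | C=CC(=O)Cl | starting material
23 | [(1S,2R,3R,5R)-3-(acryloyloxy)-5-(2,2-dimethyl-1,3-dioxan-5-yl)-2-methylcyclopentyl]methyl acrylate | C=CC(=O)OC[C@@H]1[C@@H](C)[C@H](OC(=O)C=C)C[C@H]1C2COC(C)(C)OC2 | intermediate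
24 | 4,4-diethoxybut-1-ene | C=CCC(OCC)OCC | starting material
25 | [(1S,2R,3R,5R)-3-{[(2E)-5,5-diethoxypent-2-enoyl]oxy}-5-(2,2-dimethyl-1,3-dioxan-5-yl)-2-methylcyclopentyl]methyl (2E)-5,5-diethoxypent-2-enoate | CCOC(OCC)C/C=C/C(=O)OC[C@@H]1[C@@H](C)[C@H](OC(=O)/C=C/CC(OCC)OCC)C[C@H]1C2COC(C)(C)OC2 | intermediate (key-step precursor)
26 | [(1S,2R,3R,5R)-3-{[(3S,4E)-3-(2,2-diethoxyethyl)-4-(diethoxymethyl)hex-4-enoyl]oxy}-5-(2,2-dimethyl-1,3-dioxan-5-yl)-2-methylcyclopentyl]methyl (3S,4E)-3-(2,2-diethoxyethyl)-4-(diethoxymethyl)hex-4-enoate | C/C=C(/C(OCC)OCC)[C@@H](CC(OCC)OCC)CC(=O)OC[C@@H]1[C@@H](C)[C@H](OC(=O)C[C@H](CC(OCC)OCC)/C(C(OCC)OCC)=C\C)C[C@H]1C2COC(C)(C)OC2 | intermediate (key-step product)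
27 | [(1S,2R,3R,5R)-5-(1,3-dihydroxypropan-2-yl)-3-{[(3S,4E)-4-formyl-3-(2-oxoethyl)hex-4-enoyl]oxy}-2-methylcyclopentyl]methyl (3S,4E)-4-formyl-3-(2-oxoethyl)hex-4-enoate | C/C=C(/C=O)[C@@H](CC=O)CC(=O)OC[C@@H]1[C@@H](C)[C@H](OC(=O)C[C@H](CC=O)/C(C=O)=C\C)C[C@H]1C(CO)CO | target

**Step count**

Total step count: 19. Longest linear sequence: 16 steps (steps 1–12 and 16–19, from (S)-carvone); the boronate branch (steps 13–15) has 3 steps.

**Steps most likely to fail**

1. Step 18 (two-directional 1,4-addition). What may go wrong: transmetalation or insertion of the hindered α-branched alkenyl group is slower than its protodeboronation, so the second arm is not converted, or facial selectivity at one arm is insufficient.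
Fallback (sets out from 24, 20 and 15; comes back at 26): the C3 centre is set on a small substrate by auxiliary control and the finished acid is then attached to the core. Cross-metathesis of 24 with (R)-3-acryloyl-4-phenyloxazolidin-2-one, using the ruthenium catalyst of step 17, would give (R)-3-[(2E)-5,5-diethoxypent-2-enoyl]-4-phenyloxazolidin-2-one F1. The alkenyllithium 20 would be transmetalated with MgBr2·OEt2 to [(2Z)-1,1-diethoxybut-2-en-2-yl]magnesium bromide F2 and added to F1 in the presence of CuBr·SMe2 (THF/Me2S, −40 °C). In the magnesium-chelated s-cis imide the phenyl group covers the Cβ-Re face, so addition should occur on the Cβ-Si face and give (R)-3-[(3S,4E)-3-(2,2-diethoxyethyl)-4-(diethoxymethyl)hex-4-enoyl]-4-phenyloxazolidin-2-one F3. LiOH/H2O2 (THF/H2O, 0 °C, work-up buffered near pH 5) would release (3S,4E)-3-(2,2-diethoxyethyl)-4-(diethoxymethyl)hex-4-enoic acid F4 and the auxiliary. Esterification of both hydroxyls of 15 with two equivalents of F4 (EDC·HCl, DMAP, CH2Cl2) would then give 26.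

2. Step 19 (global unmasking). What may go wrong: the five acetal functions hydrolyse at unequal rates, so that liberated aldehydes are exposed to acid and to the freed 1,3-diol (re-acetalisation, oligomerisation) before the last acetal has been cleaved.
Fallback (sets out from 26; comes back at 27): the diol is released first and masked again as silyl ethers, so that the aldehydes are unmasked without aqueous acid and the last step is a buffered fluoride desilylation. PPTS in ethanol (40 °C) would remove the acetonide while the diethyl acetals only exchange with the solvent, giving the diol tetraacetal F5. TBSCl/imidazole (DMF) would give the bis(silyl ether) tetraacetal F6. TESOTf/2,4,6-collidine (CH2Cl2, 0 °C) followed by water would cleave the four acetals through collidinium intermediates to give the bis(silyl ether) tetra-aldehyde F7. HF·pyridine in THF/pyridine (0 °C) would then remove the two primary silyl ethers to give 27.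

3. Step 10 (directed hydrogenation). What may go wrong: the tetrasubstituted alkene is not reduced because the 1,3-related hydroxyls bind the iridium centre too firmly or the catalyst deactivates, or facial control is lost.
Fallback (sets out from 10; comes back at 13): the conjugated enal is hydrogenated heterogeneously under steric control, which also bypasses steps 9 and 11. K2CO3 in methanol (0 °C) would cleave the benzoate of 10 to (3R,5S)-5-(2,2-dimethyl-1,3-dioxan-5-yl)-3-hydroxy-2-methylcyclopent-1-ene-1-carbaldehyde F8. Hydrogenation over 10% Pd/C (H2, EtOAc, rt) should add hydrogen to the conjugated C=C from the face opposite the dioxanyl group, which is also the hydroxyl-bearing face, and give 13. Any epimer formed at the formyl carbon is 14, the next intermediate, so the material would enter step 12 directly.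

**Further compounds**

F1 | step 18 | (R)-3-[(2E)-5,5-diethoxypent-2-enoyl]-4-phenyloxazolidin-2-one | CCOC(OCC)C/C=C/C(=O)N1[C@H](c2ccccc2)COC1=O
F2 | step 18 | [(2Z)-1,1-diethoxybut-2-en-2-yl]magnesium bromide | C/C=C(\[Mg]Br)C(OCC)OCC
F3 | step 18 | (R)-3-[(3S,4E)-3-(2,2-diethoxyethyl)-4-(diethoxymethyl)hex-4-enoyl]-4-phenyloxazolidin-2-one | C/C=C(/C(OCC)OCC)[C@@H](CC(OCC)OCC)CC(=O)N1[C@H](c2ccccc2)COC1=O
F4 | step 18 | (3S,4E)-3-(2,2-diethoxyethyl)-4-(diethoxymethyl)hex-4-enoic acid | C/C=C(/C(OCC)OCC)[C@@H](CC(OCC)OCC)CC(=O)O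
F5 | step 19 | [(1S,2R,3R,5R)-3-{[(3S,4E)-3-(2,2-diethoxyethyl)-4-(diethoxymethyl)hex-4-enoyl]oxy}-5-(1,3-dihydroxypropan-2-yl)-2-methylcyclopentyl]methyl (3S,4E)-3-(2,2-diethoxyethyl)-4-(diethoxymethyl)hex-4-enoate | C/C=C(/C(OCC)OCC)[C@@H](CC(OCC)OCC)CC(=O)OC[C@@H]1[C@@H](C)[C@H](OC(=O)C[C@H](CC(OCC)OCC)/C(C(OCC)OCC)=C\C)C[C@H]1C(CO)CO
F6 | step 19 | bis(tert-butyldimethylsilyl) ether of F5 at the two primary hydroxyls of the propane-1,3-diol unit | C/C=C(/C(OCC)OCC)[C@@H](CC(OCC)OCC)CC(=O)OC[C@@H]1[C@@H](C)[C@H](OC(=O)C[C@H](CC(OCC)OCC)/C(C(OCC)OCC)=C\C)C[C@H]1C(CO[Si](C)(C)C(C)(C)C)CO[Si](C)(C)C(C)(C)C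
F7 | step 19 | bis(tert-butyldimethylsilyl) ether of 27 at the two primary hydroxyls of the propane-1,3-diol unit | C/C=C(/C=O)[C@@H](CC=O)CC(=O)OC[C@@H]1[C@@H](C)[C@H](OC(=O)C[C@H](CC=O)/C(C=O)=C\C)C[C@H]1C(CO[Si](C)(C)C(C)(C)C)CO[Si](C)(C)C(C)(C)C
F8 | step 10 | (3R,5S)-5-(2,2-dimethyl-1,3-dioxan-5-yl)-3-hydroxy-2-methylcyclopent-1-ene-1-carbaldehyde | O=CC1=C(C)[C@H](O)C[C@H]1C2COC(C)(C)OC2
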